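The runs are calculated from invented constants, and the scatter is random.

X is the branch point of this scheme: G and D make it, and each X then goes either with Q into J or with a second G into Z, so we follow two rates at X, the one with Q and the one with G.

| setting | south | north-east | north-west | Tuesday's | Monday's | Saturday's | Wednesday's | Sunday's |
|---|---|---|---|---|---|---|---|---|
| G | 20 mM | 20 mM | 20 mM | 20 mM (fed, over 20 h) | 20 mM | 20 mM | 20 mM | 20 mM (in portions, 3, over 20 h) |
| D | 20 mM | 20 mM | 20 mM | 20.0 mM | 20.0 mM (fed, over 20 h) | 20.0 mM (fed, over 2.0 h) | 20.0 mM | 20.0 mM |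
| Q | 14 mM | 7 mM | 28 mM | 14.0 mM | 14.0 mM | 14.0 mM | 14.0 mM | 14.0 mM |
| remark | run made earlier | run made earlier | run made earlier | all else is in the flask from the start; the feed brings no volume worth counting | all else is in the flask from the start; the feed brings no volume worth counting | all else is in the flask from the start; the feed brings no volume worth counting | everything together at the start | first portion at the start, last at 20 h |
| time |  |  |  | 30 h | 30 h | 30 h | 30 h | 30 h |

- south (time / h: J / %, Z / %): 2.50: 8.4, 8.4; 5.00: 19.1, 17.4; 8.00: 27.6, 24.0; 10.0: 32.5, 27.8; 12.0: 35.1, 29.9; 15.0: 39.0, 32.3; 20.0: 45.3, 34.5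
- north-east (time / h: J / %, Z / %): 1.00: 1.6, 2.9; 3.00: 6.3, 12.8; 5.00: 11.3, 20.4; 8.00: 17.0, 30.7; 10.0: 20.1, 35.4; 15.0: 24.7, 43.0; 20.0: 28.1, 46.9
- north-west (time / h: J / %, Z / %): 1.00: 3.5, 1.7; 3.00: 17.5, 8.3; 5.00: 26.9, 12.2; 8.00: 37.8, 16.8; 10.0: 44.1, 18.3; 15.0: 53.1, 19.7; 20.0: 57.3, 22.0

(scatter of a reading: 0.5 percentage points)

- percent here means G units held: one Z counts as two
- reactions considered so far: G + D -> X; Q + X -> J; G + X -> Z

1. the flask with the highest share of J in J plus Z ("all alike" if they lie within 1.5 percentage points) (Tuesday's / Monday's / Saturday's / Wednesday's / Sunday's / all alike)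
2. share of J in J plus Z at the end, Tuesday's
3. share of J in J plus Z at the end, Monday's
4. share of J in J plus Z at the end, Saturday's
5. share of J in J plus Z at the end, Wednesday's
6. share of J in J plus Z at the end, Sunday's

D stands in neither rate, and X stands in both, so their ratio holds Q over G. The early readings show it: J over Z in G units is 0.492 in the north-east run, 1.00 in the south run and 2.11 in the north-west run, while the charged Q over G is 0.350, 0.700 and 1.40. Their quotient, averaged, is 1.45, as read: the odds constant (a selectivity factor), the early J over Z per unit of charged Q over G. It is a working figure for early odds and not the odds at equal Q and G, because it is read from amounts gathered up to 2.50 h or 3.00 h, and by 2.50 h the south run already holds 16.8% of its G charge in J and Z. With q and g the fractions of the whole Q and G charges in the flask at the opening, we reckon the early odds as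

w = 1.45 × (Q charge / G charge) × q / g

For the opening hours this gives

Wednesday's and Monday's: w = 1.01
Sunday's, first portion: w = 3.04

We therefore expect Sunday's above Wednesday's, and Tuesday's, whose slow feed also holds g down, above Wednesday's too; but we reckon no figure for Tuesday's, so we leave open which of these two leads, and we expect no lift for Monday's, which opens at Wednesday's w. Wednesday's repeats the south run, whose share at 20.0 h reads 56.8%.

The forecast gave 66% for Sunday's, 64.5% for Tuesday's, 58% for Wednesday's, 58.3% for Saturday's and 55% for Monday's, naming Sunday's with the caution "Sunday's lead over Tuesday's is small and within my arithmetic error".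

The flasks give 66.5% for Sunday's, 63.6% for Tuesday's, 57.6% for Wednesday's, 57.4% for Saturday's and 54.3% for Monday's.

    G + D → X (k = 0.00210 M⁻¹ s⁻¹)
    Q + X → J (k = 0.00690 M⁻¹ s⁻¹)
    G + X → Z (k = 0.00290 M⁻¹ s⁻¹)

Monday's opened at a reckoned w = 1.01 and ended with a J share of 54.3%. A neighbouring flask keeps Monday's recipe but is charged with 5.0 mM of G, so the same reckoning gives an opening w of 4.05, larger than Monday's. That neighbour ended with a J share of 87.1%, higher than Monday's, with 7.25% of its G charge still present as G and 11.3% held in Z.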